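**Retrosynthetic overview**

1. The target is a diarylmethane. Ring A carries butyryl at C1, hydroxyls at C2 and C6, methyl at C3, a methyl ether at C4 and the CH2 bridge at C5; ring B is a 3-acetyl-2,4,6-trihydroxy-5-methylphenyl group. The last disconnection is hydrogenolysis of five benzyl ethers.
2. The strategy rests on the fact that the two free oxygens of ring A (C2, C6) flank the acyl carbon C1, while the third oxygen (C4, para) is a methyl ether. C2–O and C6–O are therefore made from C–F bonds by a double substitution activated by the butyryl ketone, and C4–OMe comes from an anisole.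
3. The C5–CH2 bond is made by Negishi coupling of a ring A arylzinc with a ring B benzylic bromide. The hexasubstitution of ring A is written onto 3,5-difluoroanisole by three lithiations: between the fluorines (butanal), then twice between fluorine and methoxyl (iodomethane, then zinc).
4. Ring B comes from 2,4,6-trihydroxy-3-methylacetophenone by formylation, benzylation, reduction and bromination.
5. No ring is formed; both benzene rings are bought. The order is ring A core (steps 1–3), ring B (steps 4–7), union (step 8), ketone (steps 9–10), key step, deprotection.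

Key step: step 11

Remark: the carbinol centre made in step 1 is carried as a racemate (compounds 4–7 and 14–17) and is removed by the oxidation in step 10; the target has no stereocentre.

**Route**

Step 1
Reactants: 1 3,5-difluoroanisole; 2 butanal
Product: 4 rac-1-(2,6-difluoro-4-methoxyphenyl)butan-1-ol, via 2,6-difluoro-4-methoxyphenyllithium 3 (not isolated)
Conditions: n-BuLi, THF, −78 °C; then 2, −78 → 0 °C; then H2O
Reagents that add atoms: none
Why: Directed ortho-lithiation removes the most acidic ring hydrogen, the one between the two fluorines, and 1,2-addition of the aryllithium to the aldehyde gives a carbinol whose new stereocentre is racemic and is erased in step 10.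

Step 2
Reactants: 4 rac-1-(2,6-difluoro-4-methoxyphenyl)butan-1-ol
Product: 5 rac-tert-butyl[1-(2,6-difluoro-4-methoxyphenyl)butoxy]dimethylsilane
Conditions: TBSCl, imidazole, DMF, rt
Reagents that add atoms: tert-butyldimethylsilyl chloride, CC(C)(C)[Si](C)(C)Cl
Why: Standard silylation of a secondary benzylic alcohol masks the future ketone as an ether that has no acidic O–H and should tolerate the two later lithiations.

Step 3
Reactants: 5 rac-tert-butyl[1-(2,6-difluoro-4-methoxyphenyl)butoxy]dimethylsilane
Product: 7 rac-tert-butyl[1-(2,6-difluoro-4-methoxy-3-methylphenyl)butoxy]dimethylsilane, via 3-[1-(tert-butyldimethylsilyloxy)butyl]-2,4-difluoro-6-methoxyphenyllithium 6 (not isolated)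
Conditions: s-BuLi, THF, −78 °C; then MeI, −78 → −20 °C
Reagents that add atoms: iodomethane, CI
Why: Directed ortho-lithiation takes one of the two equivalent ring hydrogens lying between a fluorine and the methoxyl (more acidic than the benzylic C–H next to the silyloxy group), the aryllithium is kept at −78 °C so that LiF is not lost to an aryne, and SN2 methylation sets the C3 methyl of ring A.

Step 4
Reactants: 8 2,4,6-trihydroxy-3-methylacetophenone
Product: 10 3-acetyl-2,4,6-trihydroxy-5-methylbenzaldehyde, via aryl iminium chloride 9 (not isolated)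
Conditions: POCl3, DMF, EtOAc, 0 °C → rt; then H2O, 50 °C
Reagents that add atoms: N,N-dimethylformamide, CN(C)C=O; water, O
Why: Vilsmeier–Haack formylation attacks the only unsubstituted carbon of the strongly activated phloroglucinol ring, and hydrolysis of the iminium salt should give the aldehyde.

Step 5
Reactants: 10 3-acetyl-2,4,6-trihydroxy-5-methylbenzaldehyde
Product: 11 3-acetyl-2,4,6-tris(benzyloxy)-5-methylbenzaldehyde
Conditions: BnBr (excess), K2CO3, DMF, 60 °C
Reagents that add atoms: benzyl bromide, BrCc1ccccc1
Why: Williamson etherification in a polar aprotic solvent alkylates the three acidic, carbonyl-stabilised phenoxides on oxygen, and heating with excess bromide should drive the hydrogen-bonded hydroxyls to completion.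

Step 6
Reactants: 11 3-acetyl-2,4,6-tris(benzyloxy)-5-methylbenzaldehyde
Product: 12 1-[2,4,6-tris(benzyloxy)-3-(hydroxymethyl)-5-methylphenyl]ethan-1-one
Conditions: NaBH4, THF–MeOH, −20 °C
Reagents that add atoms: none
Why: Borohydride reduction is chemoselective for the aldehyde because the acetyl group, flanked by two benzyloxy groups and twisted out of conjugation, is far more hindered and less electrophilic at low temperature.

Step 7
Reactants: 12 1-[2,4,6-tris(benzyloxy)-3-(hydroxymethyl)-5-methylphenyl]ethan-1-one
Product: 13 1-[2,4,6-tris(benzyloxy)-3-(bromomethyl)-5-methylphenyl]ethan-1-one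
Conditions: CBr4, PPh3, CH2Cl2, 0 °C
Reagents that add atoms: tetrabromomethane, BrC(Br)(Br)Br
Why: Appel bromination converts the primary benzylic alcohol to the bromide under neutral conditions that leave the ketone and benzyl ethers untouched, and the electron-rich bromide is used at once without chromatography.

Step 8
Reactants: 7 rac-tert-butyl[1-(2,6-difluoro-4-methoxy-3-methylphenyl)butoxy]dimethylsilane; 13 1-[2,4,6-tris(benzyloxy)-3-(bromomethyl)-5-methylphenyl]ethan-1-one
Product: 16 rac-1-[2,4,6-tris(benzyloxy)-3-({3-[1-(tert-butyldimethylsilyloxy)butyl]-2,4-difluoro-6-methoxy-5-methylphenyl}methyl)-5-methylphenyl]ethan-1-one, via aryllithium 14 (not isolated), via arylzinc chloride 15 (not isolated)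
Conditions: 7, s-BuLi, THF, −78 °C; ZnCl2, −78 °C → rt; then 13, Pd(OAc)2 (cat.), SPhos (2-dicyclohexylphosphino-2',6'-dimethoxybiphenyl), THF, 50 °C
Reagents that add atoms: none
Why: Directed ortho-lithiation removes the last ring hydrogen of 7 (between fluorine and methoxyl), transmetalation to zinc at −78 °C gives an arylzinc that no longer loses fluoride and tolerates the acetyl group of 13, and Negishi cross-coupling at zerovalent palladium bearing the bulky biarylphosphine joins C5 of ring A to the benzylic carbon.

Step 9
Reactants: 16 silyl ether from step 8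
Product: 17 rac-1-[2,4,6-tris(benzyloxy)-3-{[2,4-difluoro-3-(1-hydroxybutyl)-6-methoxy-5-methylphenyl]methyl}-5-methylphenyl]ethan-1-one
Conditions: TBAF, THF, 0 °C → rt; then H2O
Reagents that add atoms: none
Why: Fluoride-induced desilylation, driven by Si–F bond formation, frees the secondary carbinol without touching the benzyl ethers, the aryl fluorides or the acetyl group.

Step 10
Reactants: 17 carbinol from step 9
Product: 18 1-[3-({3-acetyl-2,4,6-tris(benzyloxy)-5-methylphenyl}methyl)-2,6-difluoro-4-methoxy-5-methylphenyl]butan-1-one
Conditions: Dess–Martin periodinane, CH2Cl2, rt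
Reagents that add atoms: none
Why: Dess–Martin oxidation converts the secondary benzylic alcohol to the butyryl ketone under neutral conditions, removes the only stereocentre and leaves the diarylmethane CH2 and the benzyl ethers untouched.

Step 11
Reactants: 18 difluoro ketone from step 10; 19 benzyl alcohol
Product: 22 1-[3-({3-acetyl-2,4,6-tris(benzyloxy)-5-methylphenyl}methyl)-2,6-bis(benzyloxy)-4-methoxy-5-methylphenyl]butan-1-one, via sodium benzyloxide 20 (not isolated), via monofluoro monobenzyl ether 21 (not isolated)
Conditions: 19 (2.5 equiv), NaH (2.4 equiv), toluene–THF, 0 °C; then 18, 0 → 80 °C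
Reagents that add atoms: benzyl alcohol (second equivalent, the same compound as 19), OCc1ccccc1
Why: Benzyloxide adds to a fluorine-bearing carbon ortho to the butyryl group to give a Meisenheimer anion whose charge lies on C1, C3 and C5 and is taken up at C1 by the ketone, fluoride then leaves, and a second equivalent of benzyloxide replaces the other fluoride by the same addition–elimination through 21 (drawn with the fluoride next to the ring methyl displaced first; the regioisomeric monoether converges on 22). The closest known reaction type is alkoxide substitution of ortho-fluoroaryl ketones, which is ortho-selective in non-polar media because the sodium ion bridges the carbonyl oxygen and the alkoxide. No ring closes and no stereocentre forms; two C–O bonds are made, each from one molecule of benzyl alcohol. The step needs substitution at C2 and C6 in preference to carbonyl addition, enolisation of the butyryl group and exchange of the C4 methoxyl. The substrate secures this because the three oxygen-bearing carbons of ring A are mutually meta, so no charge falls on C4, and because fluoride is a far better nucleofuge than methoxide while the two small ortho fluorines let the carbonyl lie near the ring plane. Hemiketal formation is reversible, and the small excess of free benzyl alcohol should return any enolate to the ketone.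

Step 12
Reactants: 22 pentabenzyl ether from step 11
Product: 23 1-[3-({3-acetyl-2,4,6-trihydroxy-5-methylphenyl}methyl)-2,6-dihydroxy-4-methoxy-5-methylphenyl]butan-1-one (target, CNP0258463.0)
Conditions: H2 (1 atm), Pd/C, EtOAc–MeOH, rt
Reagents that add atoms: none
Why: Catalytic hydrogenolysis cleaves all five benzylic C–O bonds to toluene, while the aryl ketones (hydrogen-bonded to the freed ortho hydroxyls), the methyl ether and the diarylmethane bridge should not be reduced under one atmosphere of hydrogen.

**Compound list**

1 | 3,5-difluoroanisole | COc1cc(F)cc(F)c1 | starting material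
2 | butanal | CCCC=O | starting material
3 | 2,6-difluoro-4-methoxyphenyllithium | [Li]c1c(F)cc(OC)cc1F | intermediate
4 | rac-1-(2,6-difluoro-4-methoxyphenyl)butan-1-ol | CCCC(O)c1c(F)cc(OC)cc1F | intermediate
5 | rac-tert-butyl[1-(2,6-difluoro-4-methoxyphenyl)butoxy]dimethylsilane | CCCC(O[Si](C)(C)C(C)(C)C)c1c(F)cc(OC)cc1F | intermediate
6 | 3-[1-(tert-butyldimethylsilyloxy)butyl]-2,4-difluoro-6-methoxyphenyllithium | CCCC(O[Si](C)(C)C(C)(C)C)c1c(F)c([Li])c(OC)cc1F | intermediate
7 | rac-tert-butyl[1-(2,6-difluoro-4-methoxy-3-methylphenyl)butoxy]dimethylsilane | CCCC(O[Si](C)(C)C(C)(C)C)c1c(F)c(C)c(OC)cc1F | intermediate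
8 | 2,4,6-trihydroxy-3-methylacetophenone | CC(=O)c1c(O)cc(O)c(C)c1O | starting material
9 | (3-acetyl-2,4,6-trihydroxy-5-methylphenyl)methylidene-dimethyliminium chloride | CC(=O)c1c(O)c(C=[N+](C)C)c(O)c(C)c1O.[Cl-] | intermediate
10 | 3-acetyl-2,4,6-trihydroxy-5-methylbenzaldehyde | CC(=O)c1c(O)c(C=O)c(O)c(C)c1O | intermediate
11 | 3-acetyl-2,4,6-tris(benzyloxy)-5-methylbenzaldehyde | CC(=O)c1c(OCc2ccccc2)c(C=O)c(OCc2ccccc2)c(C)c1OCc1ccccc1 | intermediate
12 | 1-[2,4,6-tris(benzyloxy)-3-(hydroxymethyl)-5-methylphenyl]ethan-1-one | CC(=O)c1c(OCc2ccccc2)c(CO)c(OCc2ccccc2)c(C)c1OCc1ccccc1 | intermediate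
13 | 1-[2,4,6-tris(benzyloxy)-3-(bromomethyl)-5-methylphenyl]ethan-1-one | CC(=O)c1c(OCc2ccccc2)c(CBr)c(OCc2ccccc2)c(C)c1OCc1ccccc1 | intermediate
14 | 3-[1-(tert-butyldimethylsilyloxy)butyl]-2,4-difluoro-6-methoxy-5-methylphenyllithium | CCCC(O[Si](C)(C)C(C)(C)C)c1c(F)c(C)c(OC)c([Li])c1F | intermediate
15 | {3-[1-(tert-butyldimethylsilyloxy)butyl]-2,4-difluoro-6-methoxy-5-methylphenyl}zinc chloride | CCCC(O[Si](C)(C)C(C)(C)C)c1c(F)c(C)c(OC)c([Zn]Cl)c1F | intermediate
16 | rac-1-[2,4,6-tris(benzyloxy)-3-({3-[1-(tert-butyldimethylsilyloxy)butyl]-2,4-difluoro-6-methoxy-5-methylphenyl}methyl)-5-methylphenyl]ethan-1-one | CCCC(O[Si](C)(C)C(C)(C)C)c1c(F)c(C)c(OC)c(Cc2c(OCc3ccccc3)c(C)c(OCc3ccccc3)c(C(C)=O)c2OCc2ccccc2)c1F | intermediate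
17 | rac-1-[2,4,6-tris(benzyloxy)-3-{[2,4-difluoro-3-(1-hydroxybutyl)-6-methoxy-5-methylphenyl]methyl}-5-methylphenyl]ethan-1-one | CCCC(O)c1c(F)c(C)c(OC)c(Cc2c(OCc3ccccc3)c(C)c(OCc3ccccc3)c(C(C)=O)c2OCc2ccccc2)c1F | intermediate
18 | 1-[3-({3-acetyl-2,4,6-tris(benzyloxy)-5-methylphenyl}methyl)-2,6-difluoro-4-methoxy-5-methylphenyl]butan-1-one | CCCC(=O)c1c(F)c(C)c(OC)c(Cc2c(OCc3ccccc3)c(C)c(OCc3ccccc3)c(C(C)=O)c2OCc2ccccc2)c1F | intermediate
19 | benzyl alcohol | OCc1ccccc1 | starting material
20 | sodium benzyloxide | [Na+].[O-]Cc1ccccc1 | intermediate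
21 | 1-[3-({3-acetyl-2,4,6-tris(benzyloxy)-5-methylphenyl}methyl)-6-(benzyloxy)-2-fluoro-4-methoxy-5-methylphenyl]butan-1-one | CCCC(=O)c1c(OCc2ccccc2)c(C)c(OC)c(Cc2c(OCc3ccccc3)c(C)c(OCc3ccccc3)c(C(C)=O)c2OCc2ccccc2)c1F | intermediate
22 | 1-[3-({3-acetyl-2,4,6-tris(benzyloxy)-5-methylphenyl}methyl)-2,6-bis(benzyloxy)-4-methoxy-5-methylphenyl]butan-1-one | CCCC(=O)c1c(OCc2ccccc2)c(C)c(OC)c(Cc2c(OCc3ccccc3)c(C)c(OCc3ccccc3)c(C(C)=O)c2OCc2ccccc2)c1OCc1ccccc1 | intermediate
23 | 1-[3-({3-acetyl-2,4,6-trihydroxy-5-methylphenyl}methyl)-2,6-dihydroxy-4-methoxy-5-methylphenyl]butan-1-one | CCCC(=O)c1c(O)c(C)c(OC)c(Cc2c(O)c(C)c(O)c(C(C)=O)c2O)c1O | target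

**Step count**

Total: 12 steps. Longest linear sequence: 9 steps (steps 4–12, from compound 8); the ring A branch is 8 steps (steps 1–3 and 8–12).

**Steps most likely to fail**

Step 11. The displacement may stop after the first fluoride, because the new benzyloxy group pushes the butyryl carbonyl out of the ring plane and part of the ketone is held as its enolate. Benzyloxide may also add to the carbonyl and cleave the aryl–acyl bond. The fallback gives up fluorine as the oxygen precursor and brings in a ring A that already carries its oxygens. It sets out from the ring B alcohol 12. Commercial aspidinol F1, 1-(2,6-dihydroxy-4-methoxy-3-methylphenyl)butan-1-one, would be treated with 12 and BF3·OEt2 in CH2Cl2 at −20 °C. The benzylic cation from 12 should alkylate the only free ring carbon of F1 (Friedel–Crafts benzylation) to give the tribenzyl diarylmethane F2. Hydrogenolysis of F2 (H2, Pd/C, EtOAc–MeOH) then comes back to the route at the target 23.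

Step 8. Transmetalation and reductive elimination between two doubly ortho-substituted partners may be slow, so that ionisation or homocoupling of the electron-rich benzylic bromide wins. The fallback makes the same C–C bond by carbonyl addition and then removes the oxygen. It sets out from 7 and aldehyde 11. Aryllithium 14, generated from 7 as in step 8, would be added to 11 in THF at −78 °C; addition to the aldehyde should outpace enolisation of the hindered acetyl group and give the diaryl carbinol F3 as a mixture of diastereomers. Ionic deoxygenation with Et3SiH and BF3·OEt2 in CH2Cl2 at −78 °C should reduce only the doubly benzylic position, whose cation is stabilised by the trialkoxyaryl ring, and returns to the route at 16. Steps 6 and 7 are then not needed.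

Step 5. The ambident phenoxides may be benzylated on ring carbon with loss of aromaticity, or the hydroxyl held between the two carbonyl groups may stay unalkylated. The fallback replaces phenoxide alkylation by Mitsunobu etherification, in which each phenol reacts as the acid component and no free phenoxide meets a benzylic halide. It sets out from 10, which would be treated with benzyl alcohol 19, PPh3 and diisopropyl azodicarboxylate in THF at 0 °C → rt, and comes back at 11; this fallback makes no new compound (F0).

**Further compounds**

F1 | step 11 | aspidinol, 1-(2,6-dihydroxy-4-methoxy-3-methylphenyl)butan-1-one | CCCC(=O)c1c(O)cc(OC)c(C)c1O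
F2 | step 11 | 1-[3-({3-acetyl-2,4,6-tris(benzyloxy)-5-methylphenyl}methyl)-2,6-dihydroxy-4-methoxy-5-methylphenyl]butan-1-one | CCCC(=O)c1c(O)c(C)c(OC)c(Cc2c(OCc3ccccc3)c(C)c(OCc3ccccc3)c(C(C)=O)c2OCc2ccccc2)c1O
F3 | step 8 | 1-[2,4,6-tris(benzyloxy)-3-({3-[1-(tert-butyldimethylsilyloxy)butyl]-2,4-difluoro-6-methoxy-5-methylphenyl}(hydroxy)methyl)-5-methylphenyl]ethan-1-one (mixture of diastereomers) | CCCC(O[Si](C)(C)C(C)(C)C)c1c(F)c(C)c(OC)c(C(O)c2c(OCc3ccccc3)c(C)c(OCc3ccccc3)c(C(C)=O)c2OCc2ccccc2)c1F
F0 | step 5 | none | none
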